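The numbers were drawn at random within sensible limits.

The pitfall is to treat open intermediate as a stock that grows with the substrate opened, when substrate both makes it and consumes it.

    substrate → open intermediate (k1 = 5.5 × 10⁻⁴ s⁻¹)
    partner + open intermediate → target (k2 = 0.22 L mol⁻¹ s⁻¹)
    2 partner → homo product (k3 = 0.11 L mol⁻¹ s⁻¹)
    open intermediate + capture agent → trapped intermediate (k4 = 0.088 L mol⁻¹ s⁻¹)
    substrate + open intermediate → side product (k5 = 0.21 L mol⁻¹ s⁻¹)
    target ⇌ isomer of the product (K6 = 2.6, k6 = 0.0016 s⁻¹)

| setting | south-west | south | south-east | north-east |
|---|---|---|---|---|
| substrate | 10 mM | 10 mM | 10 mM | 10 mM |
| partner | 25.0 mM | 25.0 mM (fed, over 12.5 min) | 25.0 mM | 25.0 mM |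
| capture agent | 0.500 mM | 0.500 mM | 0.500 mM | 0.500 mM |
| remark | one stirred flow tank at steady state, fed with the mixture as stated, mean residence time 250 min | all but partner at the start; partner goes in evenly over 12.5 min, the run ends at 25 min | a closed flask charged with all of it at once and left for 25 min | a single well-mixed tank run continuously and read at steady state, 25 min in it on average |
| time |  | 25 min | 25 min |  |

- percent here means substrate units held: one side product counts as two
- for a step with 2 of a species take k times the square, and two of it per event
- the stated concentrations are those of everything mixed, before any reaction; amounts are the same in each set-up
- the feed brings no volume worth counting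
- run time (south): 25 min

- the set-up with the highest amount of open intermediate at the outlet or at the end, in percent of the substrate put in ("none" if the first two lie within 2 percentage points) (south-west / south / south-east / north-east / none)
- amount of open intermediate at the outlet or at the end, in percent of the substrate put in, south-west
- amount of open intermediate at the outlet or at the end, in percent of the substrate put in, south
- amount of open intermediate at the outlet or at the end, in percent of the substrate put in, south-east
- amount of open intermediate at the outlet or at the end, in percent of the substrate put in, north-east

I reckon south-east by hand, because a closed flask needs no outlet term. Open intermediate is made at the rate of the first step. Each loss is proportional to its own amount, so it has a frequency: k times c(partner), c(substrate) or c(capture agent). When making and losing balance, the amount is the rate of making divided by the sum of these frequencies.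

I need the contents at the end of the run. Counting the third step by itself, c(partner) falls to 2.70 mM at 25 min. Counting the first step by itself, c(substrate) falls to 4.38 mM, and these give a first pass of 1.55 mM.

The fifth step also eats substrate, at a frequency set by the rising curve of c(open intermediate). I replace that curve by a mean, taken as 0.773 mM, the midpoint of a rise from nothing. Then c(substrate) ends at 3.44 mM, and the balance comes to 1.39 mM, or 13.9 % of the substrate put in. This is my balance level, the rate of making divided by the summed loss frequencies, a quasi-steady estimate for the end of the run.

To check the mean, I take the whole first pass in its place: c(substrate) then ends at 2.69 mM, and the level is 12.3 %. The error stays small, since substrate stands both above and below the fraction line. The lag is the weaker point: open intermediate follows the level within about 12.3 min, shorter than the run, but not by much.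

The forecast names south-east, with 6.2 % for south-west, 10.8 % for south, 14 % for south-east and 8.1 % for north-east, on the ground that “the open intermediate keeps accumulating late with little left to trap it”.

The simulation names south-east, with 6.21 %, 10.7 %, 13.9 % and 8.12 % in the same order.

In south-east, the loss of substrate + open intermediate to side product holds open intermediate down, as a part of the story: the run without that step ends at 30.1 % against 13.9 %. My balance level of 1.39 mM carries that loss, and on my end-of-run contents its frequency of 0.0433 min⁻¹ is higher than the 0.0357 min⁻¹ of the loss to partner. In north-east, the outlet joins the losses at 0.0400 min⁻¹, and the simulated 6.99 mM of partner and 48.1 % of substrate give 0.811 mM, which is 8.11 % against the simulated 8.12 %.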